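## Retrosynthetic overview

1. Fraxiresinol ⇐ its bis-benzyl ether ⇐ closure of the guaiacyl tetrahydrofuran ring (C8–O7–C6) from a triol made by reducing a 1-hydroxy-furofuranone.
2. 1-Hydroxy-furofuranone ⇐ ring contraction of a syringylidene 1,3-dioxane fused to the γ-lactone: the acetal carbon shifts from oxygen to the lactone α-carbon (makes C1–C2, the tertiary carbinol and the syringyl tetrahydrofuran ring).
3. Dioxane-fused lactone ⇐ cis-diol lactone + O-benzylsyringaldehyde; diol lactone ⇐ aryl Grignard + anti-aldol adduct of 3-silyloxypropanal and ethyl glyoxylate (organocatalysis sets C5, the only stereocentre that must be carried).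
4. Aryl pieces: catechol → benzyl-protected 4-bromoguaiacol; p-cresol → O-benzylsyringaldehyde.
5. Ring order: γ-lactone → 1,3-dioxane → tetrahydrofuran A (by contraction) → tetrahydrofuran B.

Assumption 1: locants C1–C8 are those of 3,7-dioxabicyclo[3.3.0]octane; the SMILES encodes (1S,2R,5R,6S) with both aryl groups exo.
Assumption 2: the (S)-diarylprolinol catalyst follows the usual hydrogen-bond-directed (proline-type) sense; if the sense proved opposite, the (R)-catalyst is used.

## Route

Step 1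
Reactants: 1 catechol
Product: 2 2-methoxyphenol (guaiacol)
Conditions: MeI (1.0 equiv), K2CO3 (1.0 equiv), acetone, reflux; base extraction removes veratrole
Reagents that add atoms: iodomethane, CI
Why: Williamson mono-O-methylation of the symmetrical diphenol; the dimethyl ether is neutral and unreacted catechol is water-soluble, so 2 is easily separated.

Step 2
Reactants: 2 2-methoxyphenol
Product: 4 1-(benzyloxy)-4-bromo-2-methoxybenzene, via 4-bromo-2-methoxyphenol 3 (not isolated)
Conditions: NBS (1.0 equiv), DMF, 0 °C; then K2CO3, BnBr (excess), rt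
Reagents that add atoms: N-bromosuccinimide, O=C1CCC(=O)N1Br; benzyl bromide, BrCc1ccccc1
Why: Electrophilic aromatic bromination in DMF goes para to the free hydroxyl, and the phenol is then capped in the same pot by Williamson benzylation.

Step 3
Reactants: 5 4-methylphenol (p-cresol)
Product: 6 4-hydroxybenzaldehyde
Conditions: O2 (1 atm), CoCl2 (1 mol %), NaOH (3 equiv), MeOH, 60 °C; then aq HCl
Reagents that add atoms: dioxygen, O=O
Why: Cobalt-catalysed autoxidation of the p-cresolate (via the quinone methide and its methanol adduct) stops at the aldehyde because the phenolate deactivates it towards further oxidation.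

Step 4
Reactants: 6 4-hydroxybenzaldehyde
Product: 7 3,5-dibromo-4-hydroxybenzaldehyde
Conditions: Br2 (2.1 equiv), AcOH, rt
Reagents that add atoms: bromine, BrBr
Why: Electrophilic aromatic bromination; only the two positions ortho to the hydroxyl are activated.

Step 5
Reactants: 7 3,5-dibromo-4-hydroxybenzaldehyde
Product: 9 4-(benzyloxy)-3,5-dimethoxybenzaldehyde, via sodium syringaldehyde phenolate 8 (not isolated)
Conditions: NaOMe (excess), CuCl (10 mol %), DMF–MeOH, 110 °C; distil off MeOH; then BnBr, 60 °C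
Reagents that add atoms: sodium methoxide, C[O-].[Na+]; benzyl bromide, BrCc1ccccc1
Why: Copper-catalysed Ullmann-type methoxylation of both aryl bromides (the classical syringaldehyde process), followed by Williamson benzylation of the phenolate already present.

Step 6
Reactants: 10 3-[(tert-butyldimethylsilyl)oxy]propanal; 11 ethyl glyoxylate (polymeric toluene solution)
Product: 12 ethyl (2R,3S)-4-[(tert-butyldimethylsilyl)oxy]-3-formyl-2-hydroxybutanoate
Conditions: (S)-α,α-bis[3,5-bis(trifluoromethyl)phenyl]prolinol (10 mol %), H2O (3 equiv), MeCN, rt; used without delay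
Reagents that add atoms: none
Why: Diarylprolinol-catalysed direct cross-aldol (enamine catalysis) gives the anti adduct; the enamine face sets C5 of the target, while the carbinol centre is erased later by enolisation.

Step 7
Reactants: 4 1-(benzyloxy)-4-bromo-2-methoxybenzene; 12 ethyl (2R,3S)-4-[(tert-butyldimethylsilyl)oxy]-3-formyl-2-hydroxybutanoate
Product: 15 (3R,4S,5S)-5-[4-(benzyloxy)-3-methoxyphenyl]-3-hydroxy-4-(hydroxymethyl)dihydrofuran-2(3H)-one, via aryl Grignard reagent 13 (not isolated), via silyl-protected lactone 14 (not isolated)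
Conditions: 4, Mg, THF, 50 °C; add 13 (2.3 equiv) to 12 + LaCl3·2LiCl (1.1 equiv), THF, −78 → 0 °C; then 1 M HCl–THF, 0 °C → rt, 1 h
Reagents that add atoms: none
Why: Lanthanum-assisted Grignard 1,2-addition to the aldehyde (no enolisation at C5, β-alkoxide chelate favours the trans product), 5-exo lactonisation of the benzylic alkoxide and acidic desilylation; the new benzylic centre is re-set in step 10, so its dr does not matter.

Step 8
Reactants: 15 (3R,4S,5S)-5-[4-(benzyloxy)-3-methoxyphenyl]-3-hydroxy-4-(hydroxymethyl)dihydrofuran-2(3H)-one; 9 4-(benzyloxy)-3,5-dimethoxybenzaldehyde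
Product: 17 (2R,4aR,5S,7aR)-2-[4-(benzyloxy)-3,5-dimethoxyphenyl]-5-[4-(benzyloxy)-3-methoxyphenyl]tetrahydro-4H-furo[3,4-d][1,3]dioxin-7(4aH)-one, via dimethyl acetal 16 (not isolated)
Conditions: 9, HC(OMe)3 (1.5 equiv), CSA (2 mol %), CH2Cl2, rt; then 15, 4 Å MS, rt; Et3N quench
Reagents that add atoms: none
Why: Acid-catalysed transacetalisation of the cis-1,3-diol gives the cis-fused arylidene 1,3-dioxane with the aryl equatorial (acetal H cis to both ring-fusion H); mild, base-free conditions keep the lactone from translactonising.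

Step 9
Reactants: 17 (2R,4aR,5S,7aR)-2-[4-(benzyloxy)-3,5-dimethoxyphenyl]-5-[4-(benzyloxy)-3-methoxyphenyl]tetrahydro-4H-furo[3,4-d][1,3]dioxin-7(4aH)-one
Product: 19 (3S,3aR,6R,6aR)-6-[4-(benzyloxy)-3,5-dimethoxyphenyl]-3-[4-(benzyloxy)-3-methoxyphenyl]-6a-hydroxytetrahydro-1H,3H-furo[3,4-c]furan-1-one, via O-dibutylboryl ether 18 (not isolated)
Conditions: n-Bu2BOTf (2.5 equiv), i-Pr2NEt (3 equiv), CH2Cl2, −78 → 0 °C; MeOH / pH 7 buffer
Reagents that add atoms: none
Why: Proposed new method: boron-mediated ring-contracting acetal O→C [1,2]-shift – Bu2BOTf chelates the lactone C=O and the α-acetal oxygen and ionises the acetal C–O bond to an aryl-stabilised oxocarbenium ion still tethered through O3–C4, i-Pr2NEt then removes the α-H of the resulting α-boryloxy lactone to give a boron enediolate whose α-carbon recombines with the oxocarbenium carbon (the tether allows only the cis-fused bicycle, so C1–C2 forms on the face of the CH2O arm and the oxygen becomes the convex tertiary carbinol, the aryl taking the exo position), turning the 1,3-dioxane into the 3-hydroxytetrahydrofuran; closest known reaction types are the Bu2BOTf/amine [1,2]-Wittig rearrangement of O-benzyl glycolate boron enolates with C-aldol of the derived enediolates, the acetal [1,2]-Wittig rearrangement of O-glycosides and the Petasis–Ferrier O→C acetal rearrangement.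

Step 10
Reactants: 19 (3S,3aR,6R,6aR)-6-[4-(benzyloxy)-3,5-dimethoxyphenyl]-3-[4-(benzyloxy)-3-methoxyphenyl]-6a-hydroxytetrahydro-1H,3H-furo[3,4-c]furan-1-one
Product: 21 (1S,2R,5R,6S)-2-[4-(benzyloxy)-3,5-dimethoxyphenyl]-6-[4-(benzyloxy)-3-methoxyphenyl]-3,7-dioxabicyclo[3.3.0]octan-1-ol, via triol 20 (not isolated)
Conditions: LiAlH4, THF, 0 °C → rt; then 2 M aq HCl to pH 1, 0 °C → rt, 30 min
Reagents that add atoms: none
Why: Hydride reduction of the lactone gives the triol, whose electron-rich benzylic alcohol ionises on acidification (SN1) and is trapped 5-exo by the primary hydroxyl with the aryl exo, the kinetic outcome of furofuran (pinoresinol-type) cyclisations; short contact limits epimerisation at the syringyl carbon.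

Step 11
Reactants: 21 (1S,2R,5R,6S)-2-[4-(benzyloxy)-3,5-dimethoxyphenyl]-6-[4-(benzyloxy)-3-methoxyphenyl]-3,7-dioxabicyclo[3.3.0]octan-1-ol
Product: 22 fraxiresinol, (1S,2R,5R,6S)-2-(4-hydroxy-3,5-dimethoxyphenyl)-6-(4-hydroxy-3-methoxyphenyl)-3,7-dioxabicyclo[3.3.0]octan-1-ol
Conditions: H2 (1 atm), 10 % Pd/C, EtOAc–MeOH, rt, monitored and stopped at full debenzylation
Reagents that add atoms: none
Why: Catalytic hydrogenolysis cleaves the two aryl benzyl ethers faster than the cyclic benzylic ethers under neutral conditions, and no stereocentre is touched.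

## Compound list

1 | catechol | Oc1ccccc1O | starting material
2 | 2-methoxyphenol | COc1ccccc1O | intermediate
3 | 4-bromo-2-methoxyphenol | COc1cc(Br)ccc1O | intermediate
4 | 1-(benzyloxy)-4-bromo-2-methoxybenzene | COc1cc(Br)ccc1OCc1ccccc1 | intermediate
5 | 4-methylphenol | Cc1ccc(O)cc1 | starting material
6 | 4-hydroxybenzaldehyde | O=Cc1ccc(O)cc1 | intermediate
7 | 3,5-dibromo-4-hydroxybenzaldehyde | O=Cc1cc(Br)c(O)c(Br)c1 | intermediate
8 | sodium 4-formyl-2,6-dimethoxyphenolate | COc1cc(C=O)cc(OC)c1[O-].[Na+] | intermediate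
9 | 4-(benzyloxy)-3,5-dimethoxybenzaldehyde | COc1cc(C=O)cc(OC)c1OCc1ccccc1 | intermediate
10 | 3-[(tert-butyldimethylsilyl)oxy]propanal | O=CCCO[Si](C)(C)C(C)(C)C | starting material
11 | ethyl glyoxylate | CCOC(=O)C=O | starting material
12 | ethyl (2R,3S)-4-[(tert-butyldimethylsilyl)oxy]-3-formyl-2-hydroxybutanoate | CCOC(=O)[C@H](O)[C@@H](C=O)CO[Si](C)(C)C(C)(C)C | intermediate
13 | [4-(benzyloxy)-3-methoxyphenyl]magnesium bromide | COc1cc([Mg]Br)ccc1OCc1ccccc1 | intermediate
14 | (3R,4S,5S)-5-[4-(benzyloxy)-3-methoxyphenyl]-4-{[(tert-butyldimethylsilyl)oxy]methyl}-3-hydroxydihydrofuran-2(3H)-one | O=C1O[C@H](c2ccc(OCc3ccccc3)c(OC)c2)[C@@H](CO[Si](C)(C)C(C)(C)C)[C@H]1O | intermediate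
15 | (3R,4S,5S)-5-[4-(benzyloxy)-3-methoxyphenyl]-3-hydroxy-4-(hydroxymethyl)dihydrofuran-2(3H)-one | O=C1O[C@H](c2ccc(OCc3ccccc3)c(OC)c2)[C@@H](CO)[C@H]1O | intermediate
16 | 2-(benzyloxy)-5-(dimethoxymethyl)-1,3-dimethoxybenzene | COC(OC)c1cc(OC)c(OCc2ccccc2)c(OC)c1 | intermediate
17 | (2R,4aR,5S,7aR)-2-[4-(benzyloxy)-3,5-dimethoxyphenyl]-5-[4-(benzyloxy)-3-methoxyphenyl]tetrahydro-4H-furo[3,4-d][1,3]dioxin-7(4aH)-one (cis-fused, acetal aryl equatorial) | O=C1O[C@H](c3ccc(OCc4ccccc4)c(OC)c3)[C@H]2CO[C@@H](c3cc(OC)c(OCc4ccccc4)c(OC)c3)O[C@@H]12 | intermediate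
18 | O-dibutylboryl ether of 19 | O=C1O[C@H](c3ccc(OCc4ccccc4)c(OC)c3)[C@H]2CO[C@H](c3cc(OC)c(OCc4ccccc4)c(OC)c3)[C@@]12OB(CCCC)CCCC | intermediate
19 | (3S,3aR,6R,6aR)-6-[4-(benzyloxy)-3,5-dimethoxyphenyl]-3-[4-(benzyloxy)-3-methoxyphenyl]-6a-hydroxytetrahydro-1H,3H-furo[3,4-c]furan-1-one | O=C1O[C@H](c3ccc(OCc4ccccc4)c(OC)c3)[C@H]2CO[C@H](c3cc(OC)c(OCc4ccccc4)c(OC)c3)[C@@]12O | intermediate
20 | (2R,3S,4R)-2-[4-(benzyloxy)-3,5-dimethoxyphenyl]-4-{(S)-[4-(benzyloxy)-3-methoxyphenyl](hydroxy)methyl}-3-(hydroxymethyl)tetrahydrofuran-3-ol | OC[C@]1(O)[C@@H](c2cc(OC)c(OCc3ccccc3)c(OC)c2)OC[C@@H]1[C@H](O)c1ccc(OCc2ccccc2)c(OC)c1 | intermediate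
21 | (1S,2R,5R,6S)-2-[4-(benzyloxy)-3,5-dimethoxyphenyl]-6-[4-(benzyloxy)-3-methoxyphenyl]-3,7-dioxabicyclo[3.3.0]octan-1-ol | COc1cc([C@H]2OC[C@]3(O)[C@@H](c4cc(OC)c(OCc5ccccc5)c(OC)c4)OC[C@H]23)ccc1OCc1ccccc1 | intermediate
22 | fraxiresinol | COc1cc([C@H]2OC[C@]3(O)[C@@H](c4cc(OC)c(O)c(OC)c4)OC[C@H]23)ccc1O | target

## Count and risks

Total step count: 11. Longest linear sequence: 7 steps (5 → 6 → 7 → 9 → 17 → 19 → 21 → 22, or 1 → 2 → 4 → 15 → 17 → 19 → 21 → 22).

Most likely to fail, step 9 (the proposed shift). Possible failures are no ionisation, recombination at the wrong carbon, or the endo epimer at C2. The fallback uses known chemistry, sets out from 15 and comes back at 21. Catalytic DBU in THF translactonises 15 to the less substituted primary-oxygen lactone, (3R,4R)-4-{(S)-[4-(benzyloxy)-3-methoxyphenyl](hydroxy)methyl}-3-hydroxydihydrofuran-2(3H)-one F3. TESCl and imidazole give its bis(triethylsilyl) ether F4. LDA at −78 °C and then 9 give the aldol adduct F5; the aldehyde enters anti to the β-substituent, as in classical lignan-lactone aldols, which is the configuration C1 needs. LiAlH4 gives the bis-silylated triol F6, and 2 M HCl in the same flask removes the silyl groups to the pentaol F7, which closes both rings by SN1 etherification to 21.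

Second, step 7 (organomagnesium addition to an epimerisable β-formyl hydroxy ester). Possible failures are enolisation or retro-aldol, which would erode C5. The fallback replaces the basic reagent by a Nozaki–Hiyama–Kishi coupling, sets out from 2 and 12 and comes back at 15. NIS in DMF gives 4-iodo-2-methoxyphenol F1, which is benzylated in the same pot (K2CO3, BnBr) to 1-(benzyloxy)-4-iodo-2-methoxybenzene F2. F2 and 12 are coupled with CrCl2 and catalytic NiCl2 in DMF at rt; the aryl-chromium(III) species is non-basic and tolerates the ester and the free hydroxyl. The same HCl work-up lactonises through 14, removes the silyl group and returns 15.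

Third, step 10 (SN1 ring closure). Possible failures are a poor exo/endo ratio at C6 or acid epimerisation at C2. The fallback closes the ring by SN2 at the primary carbon instead, sets out from 20 (isolated after a basic work-up of the hydride reduction) and comes back at 21. It needs the (S)-carbinol from the chelation-controlled addition in step 7; the minor epimer is removed at 15 or 17. TsCl, pyridine and catalytic DMAP at 0 °C sulfonylate only the primary hydroxyl to give the mono-tosylate F8, which is displaced 5-exo-tet by the benzylic hydroxyl on warming to 40 °C, with both benzylic configurations retained.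

Further compounds
F1 | step 7 | 4-iodo-2-methoxyphenol | COc1cc(I)ccc1O
F2 | step 7 | 1-(benzyloxy)-4-iodo-2-methoxybenzene | COc1cc(I)ccc1OCc1ccccc1
F3 | step 9 | (3R,4R)-4-{(S)-[4-(benzyloxy)-3-methoxyphenyl](hydroxy)methyl}-3-hydroxydihydrofuran-2(3H)-one | O=C1OC[C@H]([C@H](O)c2ccc(OCc3ccccc3)c(OC)c2)[C@H]1O
F4 | step 9 | bis(triethylsilyl) ether of F3 | O=C1OC[C@H]([C@H](O[Si](CC)(CC)CC)c2ccc(OCc3ccccc3)c(OC)c2)[C@H]1O[Si](CC)(CC)CC
F5 | step 9 | (3R,4R)-3-{(R)-[4-(benzyloxy)-3,5-dimethoxyphenyl](hydroxy)methyl}-4-{(S)-[4-(benzyloxy)-3-methoxyphenyl][(triethylsilyl)oxy]methyl}-3-[(triethylsilyl)oxy]dihydrofuran-2(3H)-one | O=C1OC[C@H]([C@H](O[Si](CC)(CC)CC)c2ccc(OCc3ccccc3)c(OC)c2)[C@@]1(O[Si](CC)(CC)CC)[C@H](O)c1cc(OC)c(OCc2ccccc2)c(OC)c1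
F6 | step 9 | bis(triethylsilyl) ether (tertiary and guaiacyl-carbinol oxygens) of F7 | OC[C@H]([C@H](O[Si](CC)(CC)CC)c1ccc(OCc2ccccc2)c(OC)c1)[C@](O[Si](CC)(CC)CC)(CO)[C@H](O)c1cc(OC)c(OCc2ccccc2)c(OC)c1
F7 | step 9 | (2S,3R)-2-{(R)-[4-(benzyloxy)-3,5-dimethoxyphenyl](hydroxy)methyl}-3-{(S)-[4-(benzyloxy)-3-methoxyphenyl](hydroxy)methyl}butane-1,2,4-triol | OC[C@H]([C@H](O)c1ccc(OCc2ccccc2)c(OC)c1)[C@](O)(CO)[C@H](O)c1cc(OC)c(OCc2ccccc2)c(OC)c1
F8 | step 10 | primary mono-tosylate of 20 | Cc1ccc(cc1)S(=O)(=O)OC[C@]1(O)[C@@H](c2cc(OC)c(OCc3ccccc3)c(OC)c2)OC[C@@H]1[C@H](O)c1ccc(OCc2ccccc2)c(OC)c1
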